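The earlier runs and the new flask are calculated for substances that don't exist; scatter was added.

Two questions stand on this flask, and one quantity answers both, so here is the quick number with its grounds.

all flasks: gas phase 40 mM (held)
- beta: substrate 0.30 M; catalyst 0.60 mM; run made earlier
- eta: substrate 0.46 M; catalyst 0.60 mM; run made earlier
- zeta: substrate 0.61 M; catalyst 1.2 mM; run made earlier
- flask: substrate 0.61 M; catalyst 0.60 mM; time 8.0 h

| run | time / h | product / % |
|---|---|---|
| beta | 0.833 | 14.4 |
| beta | 2.50 | 46.3 |
| beta | 4.00 | 70.8 |
| beta | 6.00 | 98.9 |
| eta | 1.50 | 18.3 |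
| eta | 3.00 | 36.1 |
| eta | 5.00 | 60.8 |
| eta | 6.00 | 72.6 |
| zeta | 0.833 | 7.7 |
| zeta | 2.50 | 22.7 |
| zeta | 4.00 | 37.0 |
| zeta | 6.00 | 55.4 |

(each reading ± 1 percentage point)

1. how much product there is at 8.0 h, in percent of the substrate charged
2. concentration of dissolved gas in solution at 8.0 h, in percent of saturation

- at the start none of the gas phase is in solution

In molar terms, averaged from the start, the last eta reading gives 0.0557 M h⁻¹ of product and the last zeta reading 0.0563 M h⁻¹, although zeta holds twice the catalyst of eta and more substrate. The two rates are alike, so uptake of the gas phase into solution reads as the rate-limiting step. The mean of the two readings, 0.0560 M h⁻¹, is the supply rate G, the product per litre and hour that the gas uptake can pay for.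

Let S be the substrate left, x the product formed and K the substrate level at which the rate falls to half of G. Then r = G·S/(S+K) integrates in closed form:

x + K·ln(charge/S) = G·t

The beta run supplies K, roughly, and its last reading carries the scatter:

K = 0.008703 M

For this flask, G·t = 0.448 M out of 0.61 M, or 73.4% of the charge. The K term lowers that:

y = 71.5%

Dissolved gas, as a share of saturation, is K/(S+K):

sat = 4.77%

The forecast, “limited by gas transfer”, gives 72.5% (70.5% to 74.5%) and 6% (2% to 12%), both higher than the values reckoned here.

The flask gives 72.6% of product and 2.36% of saturation.

    gas phase ⇌ dissolved gas, rate k1*(csat - [dissolved gas]) (kL = 3.90 × 10⁻⁴ s⁻¹)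
    substrate + dissolved gas + catalyst → catalyst + product (k = 160 L² mol⁻² s⁻¹)

The same G serves for this flask stopped at 5.0 h, with the time the one change. There G·t = 0.280 M, and the closed form gives 45.0%. That neighbouring flask holds 45.5% of product, with 54% of the substrate remaining and dissolved gas at 4.83 × 10⁻⁴ M.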